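The ten-membered carbocycle is disconnected at C7–C8 (germacrane numbering). The C8 carbinol next to the ring-fusion carbon C7 of the α-methylene-γ-butyrolactone is a homoallylic alcohol, C8(O)–C7–C11=C13, the retron of a carbonyl allylation. The precursor is a C6-substituted 3-(bromomethyl)butenolide tethered through the (Z)-C4=C5 alkene, the C3 silyl ether and the 1,10-epoxide to a C8 aldehyde. CrCl2-mediated intramolecular Nozaki–Hiyama allylation attacks C8 with the γ-carbon C7. It closes the carbocycle, sets C7 and C8 and unveils the exocyclic C11=C13 methylene in one operation. Mitsunobu esterification with isobutyric acid then inverts C8, and desilylation gives the target.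

Key step: step 17

Remark: locants C1–C15 used for all intermediates are those of the target's germacrane skeleton (C1/C10 epoxide, C3 and C15 hydroxyls, C4=C5 alkene, C6 lactone oxygen, C7 ring fusion, C8 ester carbon, C11–C13 lactone, C14 methyl).
Remark: (R,R)-ProPhenol is assumed to give the (S)-carbinol in step 4; if the sense is opposite, the enantiomeric ligand is used.

Step 1
Reactants: 1 3-butyn-1-ol
Product: 2 1-[(but-3-yn-1-yloxy)methyl]-4-methoxybenzene
Conditions: NaH, PMBCl, Bu4NI (cat.), THF, 0 °C → rt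
Reagents that add atoms: 4-methoxybenzyl chloride, COc1ccc(CCl)cc1
Why: Williamson etherification of the primary alkoxide installs the oxidatively removable C8 protecting group; no stereocenter is involved.

Step 2
Reactants: 2 1-[(but-3-yn-1-yloxy)methyl]-4-methoxybenzene; 3 ethylene oxide
Product: 5 (E)-6-(4-methoxybenzyloxy)-4-methylhex-3-en-1-ol, via alkenylalane 4 (not isolated)
Conditions: AlMe3, Cp2ZrCl2 (0.2 equiv), CH2Cl2, 0 °C → rt; then n-BuLi, THF, −78 °C; then ethylene oxide, −78 → 0 °C
Reagents that add atoms: trimethylaluminium, C[Al](C)C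
Why: Negishi zirconium-catalysed carboalumination adds methyl and aluminium syn across the alkyne with aluminium at the terminus, fixing the (E)-C1=C10 geometry, and the derived alanate opens ethylene oxide with retention at C1.

Step 3
Reactants: 5 (E)-6-(4-methoxybenzyloxy)-4-methylhex-3-en-1-ol
Product: 6 (E)-6-(4-methoxybenzyloxy)-4-methylhex-3-enal
Conditions: Dess–Martin periodinane, NaHCO3, CH2Cl2, 0 °C; used crude
Reagents that add atoms: none
Why: Buffered Dess–Martin oxidation gives the β,γ-unsaturated aldehyde without base-induced migration of the alkene into conjugation.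

Step 4
Reactants: 7 (E)-but-2-enal (crotonaldehyde); 8 tert-butyldimethyl(prop-2-yn-1-yloxy)silane
Product: 10 (4S,5E)-1-(tert-butyldimethylsilyloxy)hept-5-en-2-yn-4-ol, via alkynylzinc 9 (not isolated)
Conditions: Me2Zn, (R,R)-ProPhenol (10 mol %), Ph3PO (20 mol %), toluene, 0 °C
Reagents that add atoms: none
Why: Trost dinuclear zinc ProPhenol alkynylation of an enal, in which the chiral ligand pocket differentiates the aldehyde faces and should set the carbinol (future C6) as (S).

Step 5
Reactants: 10 (4S,5E)-1-(tert-butyldimethylsilyloxy)hept-5-en-2-yn-4-ol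
Product: 12 (2Z,4S,5E)-1-(tert-butyldimethylsilyloxy)-2-iodohepta-2,5-dien-4-ol, via alkenylaluminate 11 (not isolated)
Conditions: NaAlH2(OCH2CH2OMe)2 (Red-Al), THF, 0 °C; EtOAc; then I2, −78 °C
Reagents that add atoms: iodine, [I][I]
Why: Hydroxyl-directed trans-hydroalumination places H on C5 and Al on C4 through the five-membered alanate, and iodinolysis with retention gives the (Z)-iodoalkene with iodine cis to C6, the geometry the ring alkene needs.

Step 6
Reactants: 12 (2Z,4S,5E)-1-(tert-butyldimethylsilyloxy)-2-iodohepta-2,5-dien-4-ol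
Product: 13 (2Z,4S,5E)-1-(tert-butyldimethylsilyloxy)-2-iodo-4-(triethylsilyloxy)hepta-2,5-diene
Conditions: TESCl, imidazole, CH2Cl2, 0 °C
Reagents that add atoms: chlorotriethylsilane, CC[Si](Cl)(CC)CC
Why: Silylation of the only free hydroxyl gives a temporary C6 ether that can later be removed in the presence of TBS ethers.

Step 7
Reactants: 6 (E)-6-(4-methoxybenzyloxy)-4-methylhex-3-enal; 13 (2Z,4S,5E)-1-(tert-butyldimethylsilyloxy)-2-iodo-4-(triethylsilyloxy)hepta-2,5-diene
Product: 15 (3E,7Z,9S,10E)-7-[(tert-butyldimethylsilyloxy)methyl]-1-(4-methoxybenzyloxy)-3-methyl-9-(triethylsilyloxy)dodeca-3,7,10-trien-6-ol (both C3 epimers), via alkenylchromium 14 (not isolated)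
Conditions: CrCl2, NiCl2 (1 mol %), DMSO, rt
Reagents that add atoms: none
Why: Nozaki–Hiyama–Kishi coupling (insertion of zerovalent nickel into the C–I bond with retention, transmetalation to chromium, carbonyl addition) joins C4 to C3 under non-basic conditions that the β,γ-unsaturated aldehyde tolerates; C3 is not controlled here and is set in step 9.

Step 8
Reactants: 15 C3-epimeric allylic alcohol
Product: 16 (3E,7Z,9S,10E)-7-[(tert-butyldimethylsilyloxy)methyl]-1-(4-methoxybenzyloxy)-3-methyl-9-(triethylsilyloxy)dodeca-3,7,10-trien-6-one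
Conditions: Dess–Martin periodinane, NaHCO3, CH2Cl2, 0 °C
Reagents that add atoms: none
Why: Dess–Martin oxidation of the allylic alcohol converges both C3 epimers on one enone under non-basic conditions.

Step 9
Reactants: 16 C3 enone
Product: 17 (3E,6S,7Z,9S,10E)-7-[(tert-butyldimethylsilyloxy)methyl]-1-(4-methoxybenzyloxy)-3-methyl-9-(triethylsilyloxy)dodeca-3,7,10-trien-6-ol
Conditions: (R)-2-methyl-CBS-oxazaborolidine (20 mol %), catecholborane, toluene, −78 °C
Reagents that add atoms: none
Why: Corey–Bakshi–Shibata reduction, with the α-branched alkenyl group as the large and the C2 methylene as the small substituent, should give the (3S)-alcohol from the (R)-catalyst by reagent control.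

Step 10
Reactants: 17 (3S)-allylic alcohol
Product: 18 C3 TBS ether of 17 ((3S,6S) in germacrane locants)
Conditions: TBSOTf, 2,6-lutidine, CH2Cl2, −78 °C
Reagents that add atoms: tert-butyldimethylsilyl trifluoromethanesulfonate, CC(C)(C)[Si](C)(C)OS(=O)(=O)C(F)(F)F
Why: Silyl triflate silylation protects the hindered secondary allylic hydroxyl at low temperature without touching the TES or PMB ethers.

Step 11
Reactants: 18 C3 TBS ether
Product: 19 (1R,3S,6S,10R)-1,10-epoxide of 18
Conditions: D-fructose-derived Shi ketone (0.3 equiv), Oxone (KHSO5·0.5KHSO4·0.5K2SO4), K2CO3, Bu4NHSO4, MeCN/dimethoxymethane/aq. Na2B4O7 buffer, 0 °C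
Reagents that add atoms: potassium peroxymonosulfate, [K+].[O-]S(=O)(=O)OO
Why: Shi asymmetric epoxidation, in which the chiral dioxirane attacks the only alkene not deactivated by allylic oxygen (C1=C10) through the spiro transition state; for an (E)-trisubstituted alkene and this ketone it should give the (1R,10R)-epoxide.

Step 12
Reactants: 19 (1R,3S,6S,10R)-epoxide
Product: 20 C6 alcohol ((1R,3S,6S,10R); TES removed)
Conditions: HF·pyridine, excess pyridine, THF, 0 °C
Reagents that add atoms: none
Why: The secondary TES ether is cleaved by buffered HF·pyridine much faster than the two TBS ethers, and the buffered medium spares the epoxide.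

Step 13
Reactants: 20 C6 alcohol; 21 2-(bromomethyl)acrylic acid
Product: 22 C6 2-(bromomethyl)acrylate ((1R,3S,6S,10R))
Conditions: DIC, DMAP (5 mol %), CH2Cl2, −20 → 0 °C
Reagents that add atoms: none
Why: Steglich esterification of the single free hydroxyl; low temperature and only catalytic DMAP limit attack on the allylic bromide.

Step 14
Reactants: 22 C6 2-(bromomethyl)acrylate
Product: 23 3-(bromomethyl)butenolide ((1R,3S,6R,10R); C6 descriptor changes by priority only)
Conditions: second-generation Hoveyda–Grubbs catalyst (10 mol %), toluene, 80 °C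
Reagents that add atoms: none
Why: Ring-closing metathesis starts at the propenyl group and closes onto the acrylate to give the five-membered butenolide with loss of propene; the hindered trisubstituted C4=C5 alkene stays out and C6 is untouched.

Step 15
Reactants: 23 3-(bromomethyl)butenolide
Product: 24 C8 primary alcohol ((1R,3S,6R,10R))
Conditions: DDQ, CH2Cl2/pH 7 phosphate buffer, 0 °C
Reagents that add atoms: none
Why: Oxidative cleavage of the PMB ether by DDQ under buffered conditions leaves the silyl ethers, epoxide, lactone and allylic bromide intact.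

Step 16
Reactants: 24 C8 primary alcohol
Product: 25 C8 aldehyde ((1R,3S,6R,10R))
Conditions: Dess–Martin periodinane, NaHCO3, CH2Cl2, 0 °C; used at once
Reagents that add atoms: none
Why: Buffered Dess–Martin oxidation gives the β,γ-epoxy aldehyde under non-basic conditions, and immediate use avoids epoxide-opening elimination.

Step 17
Reactants: 25 C8 aldehyde
Product: 27 (1R,3S,6R,7R,8S,10R)-8-hydroxy germacranolide 3,15-bis-TBS ether, via allylchromium 26 (not isolated)
Conditions: CrCl2 (10 equiv), THF, rt, slow addition of 25 (final 0.002 M)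
Reagents that add atoms: none
Why: CrCl2 reduces the allylic bromide in two one-electron steps to allylchromium 26 (trivalent chromium), which adds to the C8 aldehyde through its γ-carbon C7 in a six-membered Zimmerman–Traxler transition state with allylic transposition, so the C7–C8 bond and the exocyclic C11=C13 alkene arise together. The closest known reaction types are the Nozaki–Hiyama allylation used for macrocyclization and the Barbier allylation of aldehydes with 3-(bromomethyl)butenolides. The ten-membered carbocycle closes by attack on the tethered carbonyl with the C=O exocyclic to the new ring (10-exo-trig), helped by high dilution and by the (Z)-alkene, epoxide and butenolide that shorten the conformational space of the tether. C7 is controlled by C6, because the aldehyde can reach only the butenolide face anti to the C5 substituent without severe strain, which gives the trans-fused lactone (7R). C8 is controlled by the chair transition state in which C9 sits pseudo-equatorial and antiperiplanar to C11, which should give the 7,8-anti (8S, 8α) carbinol. The step needs γ- over α-attack, secured by the closed transition state, and chemoselectivity for the allylic bromide over epoxide, lactone and silyl ethers, secured by the mildness of divalent chromium.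

Step 18
Reactants: 27 (8S)-hydroxy germacranolide bis-TBS ether
Product: 28 (1R,3S,6R,7R,8R,10R)-8-isobutyrate 3,15-bis-TBS ether
Conditions: isobutyric acid, PPh3, DIAD (betaine pre-formed), toluene, 0 °C → rt
Reagents that add atoms: isobutyric acid, CC(C)C(=O)O
Why: Mitsunobu esterification proceeds by SN2 displacement of the C8 alkoxyphosphonium by isobutyrate, inverting 8S to the required 8R ester.

Step 19
Reactants: 28 8-isobutyrate bis-TBS ether
Product: 29 target CNP0219050.1
Conditions: HF·pyridine, excess pyridine, THF, 0 °C → rt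
Reagents that add atoms: none
Why: Fluoride-driven cleavage of both TBS ethers in buffered HF·pyridine should spare the epoxide, isobutyrate and α-methylene lactone and releases the C3 and C15 hydroxyls.

Compound list
1 | 3-butyn-1-ol | C#CCCO | starting material
2 | 1-[(but-3-yn-1-yloxy)methyl]-4-methoxybenzene | C#CCCOCc1ccc(OC)cc1 | intermediate
3 | ethylene oxide | C1CO1 | starting material
4 | [(E)-4-(4-methoxybenzyloxy)-2-methylbut-1-en-1-yl]dimethylalane | C[Al](C)/C=C(\C)CCOCc1ccc(OC)cc1 | intermediate (not isolated)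
5 | (E)-6-(4-methoxybenzyloxy)-4-methylhex-3-en-1-ol | OCC/C=C(\C)CCOCc1ccc(OC)cc1 | intermediate
6 | (E)-6-(4-methoxybenzyloxy)-4-methylhex-3-enal | O=CC/C=C(\C)CCOCc1ccc(OC)cc1 | intermediate
7 | (E)-but-2-enal (crotonaldehyde) | C/C=C/C=O | starting material
8 | tert-butyldimethyl(prop-2-yn-1-yloxy)silane | C#CCO[Si](C)(C)C(C)(C)C | starting material
9 | [3-(tert-butyldimethylsilyloxy)prop-1-yn-1-yl](methyl)zinc | C[Zn]C#CCO[Si](C)(C)C(C)(C)C | intermediate (not isolated)
10 | (4S,5E)-1-(tert-butyldimethylsilyloxy)hept-5-en-2-yn-4-ol | O[C@@H](/C=C/C)C#CCO[Si](C)(C)C(C)(C)C | intermediate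
11 | sodium cyclic alkenylaluminate from 10 (Al bound to the C6 oxygen and to C4, two 2-methoxyethoxy ligands) | COCCO[Al-]1(OCCOC)O[C@@H](/C=C/C)C=C1CO[Si](C)(C)C(C)(C)C.[Na+] | intermediate (not isolated)
12 | (2Z,4S,5E)-1-(tert-butyldimethylsilyloxy)-2-iodohepta-2,5-dien-4-ol | O[C@@H](/C=C/C)/C=C(/CO[Si](C)(C)C(C)(C)C)I | intermediate
13 | (2Z,4S,5E)-1-(tert-butyldimethylsilyloxy)-2-iodo-4-(triethylsilyloxy)hepta-2,5-diene | CC[Si](CC)(CC)O[C@@H](/C=C/C)/C=C(/CO[Si](C)(C)C(C)(C)C)I | intermediate
14 | alkenylchromium dichloride from 13 (CrCl2 in place of iodine, geometry retained) | CC[Si](CC)(CC)O[C@@H](/C=C/C)/C=C(/CO[Si](C)(C)C(C)(C)C)[Cr](Cl)Cl | intermediate (not isolated)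
15 | (3E,7Z,9S,10E)-7-[(tert-butyldimethylsilyloxy)methyl]-1-(4-methoxybenzyloxy)-3-methyl-9-(triethylsilyloxy)dodeca-3,7,10-trien-6-ol, both epimers at the carbinol (C3) | CC[Si](CC)(CC)O[C@@H](/C=C/C)/C=C(/CO[Si](C)(C)C(C)(C)C)C(O)C/C=C(\C)CCOCc1ccc(OC)cc1 | intermediate
16 | (3E,7Z,9S,10E)-7-[(tert-butyldimethylsilyloxy)methyl]-1-(4-methoxybenzyloxy)-3-methyl-9-(triethylsilyloxy)dodeca-3,7,10-trien-6-one | CC[Si](CC)(CC)O[C@@H](/C=C/C)/C=C(/CO[Si](C)(C)C(C)(C)C)C(=O)C/C=C(\C)CCOCc1ccc(OC)cc1 | intermediate
17 | (3E,6S,7Z,9S,10E)-7-[(tert-butyldimethylsilyloxy)methyl]-1-(4-methoxybenzyloxy)-3-methyl-9-(triethylsilyloxy)dodeca-3,7,10-trien-6-ol | CC[Si](CC)(CC)O[C@@H](/C=C/C)/C=C(/CO[Si](C)(C)C(C)(C)C)[C@@H](O)C/C=C(\C)CCOCc1ccc(OC)cc1 | intermediate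
18 | C3 TBS ether of 17; germacrane locants (3S,6S), 1(10)E, 4Z, C8–OPMB, C15–OTBS, C6–OTES, (E)-propenyl on C6 | CC[Si](CC)(CC)O[C@@H](/C=C/C)/C=C(/CO[Si](C)(C)C(C)(C)C)[C@@H](O[Si](C)(C)C(C)(C)C)C/C=C(\C)CCOCc1ccc(OC)cc1 | intermediate
19 | (1R,3S,6S,10R)-1,10-epoxide of 18 (trans-epoxide) | CC[Si](CC)(CC)O[C@@H](/C=C/C)/C=C(/CO[Si](C)(C)C(C)(C)C)[C@@H](O[Si](C)(C)C(C)(C)C)C[C@H]1O[C@]1(C)CCOCc1ccc(OC)cc1 | intermediate
20 | C6 alcohol from 19, (1R,3S,6S,10R) | O[C@@H](/C=C/C)/C=C(/CO[Si](C)(C)C(C)(C)C)[C@@H](O[Si](C)(C)C(C)(C)C)C[C@H]1O[C@]1(C)CCOCc1ccc(OC)cc1 | intermediate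
21 | 2-(bromomethyl)acrylic acid | C=C(CBr)C(=O)O | starting material
22 | C6 2-(bromomethyl)acrylate of 20, (1R,3S,6S,10R) | C=C(CBr)C(=O)O[C@@H](/C=C/C)/C=C(/CO[Si](C)(C)C(C)(C)C)[C@@H](O[Si](C)(C)C(C)(C)C)C[C@H]1O[C@]1(C)CCOCc1ccc(OC)cc1 | intermediate
23 | 3-(bromomethyl)furan-2(5H)-one carrying at its C5 (germacrane C6, R) the (Z)-alkenyl chain with C15–OTBS, (3S)-OTBS, (1R,10R)-epoxide and C8–OPMB | O=C1O[C@@H](C=C1CBr)/C=C(/CO[Si](C)(C)C(C)(C)C)[C@@H](O[Si](C)(C)C(C)(C)C)C[C@H]2O[C@]2(C)CCOCc2ccc(OC)cc2 | intermediate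
24 | C8 primary alcohol from 23, (1R,3S,6R,10R) | O=C1O[C@@H](C=C1CBr)/C=C(/CO[Si](C)(C)C(C)(C)C)[C@@H](O[Si](C)(C)C(C)(C)C)C[C@H]2O[C@]2(C)CCO | intermediate
25 | C8 aldehyde from 24, (1R,3S,6R,10R) | O=C1O[C@@H](C=C1CBr)/C=C(/CO[Si](C)(C)C(C)(C)C)[C@@H](O[Si](C)(C)C(C)(C)C)C[C@H]2O[C@]2(C)CC=O | intermediate
26 | allylchromium dichloride from 25 (CrCl2 on C13) | O=C1O[C@@H](C=C1C[Cr](Cl)Cl)/C=C(/CO[Si](C)(C)C(C)(C)C)[C@@H](O[Si](C)(C)C(C)(C)C)C[C@H]2O[C@]2(C)CC=O | intermediate (not isolated)
27 | (1R,3S,6R,7R,8S,10R)-8-hydroxy-1,10-epoxy-3,15-bis(tert-butyldimethylsilyloxy)germacra-4(Z),11(13)-dien-12,6-olide (8α-OH) | C=C1C(=O)O[C@@H]2/C=C(/CO[Si](C)(C)C(C)(C)C)[C@@H](O[Si](C)(C)C(C)(C)C)C[C@H]3O[C@]3(C)C[C@H](O)[C@@H]12 | intermediate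
28 | (1R,3S,6R,7R,8R,10R)-8-isobutyrate, 3,15-bis-TBS ether of the target | C=C1C(=O)O[C@@H]2/C=C(/CO[Si](C)(C)C(C)(C)C)[C@@H](O[Si](C)(C)C(C)(C)C)C[C@H]3O[C@]3(C)C[C@@H](OC(=O)C(C)C)[C@@H]12 | intermediate
29 | CNP0219050.1, (1R,3S,6R,7R,8R,10R) | C=C1C(=O)O[C@@H]2/C=C(/CO)[C@@H](O)C[C@H]3O[C@]3(C)C[C@@H](OC(=O)C(C)C)[C@@H]12 | target

Total step count: 19
Longest linear sequence: 16 steps (steps 1–3, then 7–19; the branch through steps 4–6 is equally long)

Steps most likely to fail

Step 17. The closed transition state may not discriminate the C8 faces as predicted: tether strain could force C9 pseudo-axial or a boat arrangement, so that the 8β-carbinol forms in part or entirely. The fallback sets out from 25 and uses the same chromium-mediated closure. Any (8R)-hydroxy germacranolide bis-TBS ether F1 is then acylated with retention (isobutyric anhydride, DMAP, pyridine, CH2Cl2, 0 °C), which comes back to the route at 28; the 8α-epimer 27 continues through step 18, so both epimers converge.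

Step 18. Displacement at the hindered C8 may be outrun by elimination toward C7 or C9, or by addition of the phosphine to the methylene lactone. The fallback sets out from 27. The alcohol is converted into the (8S)-chloromethanesulfonate F2 (ClCH2SO2Cl, pyridine, CH2Cl2, 0 °C). F2 is displaced with inversion by cesium isobutyrate and 18-crown-6 in toluene at 60 °C, which comes back to the route at 28.

Step 14. The ruthenium alkylidene may be deactivated by reaction with the allylic bromide before it closes onto the electron-poor acrylate. The fallback sets out from 22 and masks the halide. KOAc in DMF gives the C6 2-(acetoxymethyl)acrylate F3. Ring-closing metathesis under the step 14 conditions gives the 3-(acetoxymethyl)butenolide F4. Transesterification with Candida antarctica lipase B and n-butanol in MTBE gives the 3-(hydroxymethyl)butenolide F5. Appel bromination (CBr4, PPh3, CH2Cl2, 0 °C) comes back to the route at 23.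

Further compounds
F1 | step 17 | (1R,3S,6R,7R,8R,10R)-8-hydroxy germacranolide 3,15-bis-TBS ether (8β-OH epimer of 27) | C=C1C(=O)O[C@@H]2/C=C(/CO[Si](C)(C)C(C)(C)C)[C@@H](O[Si](C)(C)C(C)(C)C)C[C@H]3O[C@]3(C)C[C@@H](O)[C@@H]12
F2 | step 18 | (8S)-chloromethanesulfonate of 27 | C=C1C(=O)O[C@@H]2/C=C(/CO[Si](C)(C)C(C)(C)C)[C@@H](O[Si](C)(C)C(C)(C)C)C[C@H]3O[C@]3(C)C[C@H](OS(=O)(=O)CCl)[C@@H]12
F3 | step 14 | C6 2-(acetoxymethyl)acrylate (acetate in place of bromide in 22) | C=C(COC(C)=O)C(=O)O[C@@H](/C=C/C)/C=C(/CO[Si](C)(C)C(C)(C)C)[C@@H](O[Si](C)(C)C(C)(C)C)C[C@H]1O[C@]1(C)CCOCc1ccc(OC)cc1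
F4 | step 14 | 3-(acetoxymethyl)butenolide (acetate in place of bromide in 23) | O=C1O[C@@H](C=C1COC(C)=O)/C=C(/CO[Si](C)(C)C(C)(C)C)[C@@H](O[Si](C)(C)C(C)(C)C)C[C@H]2O[C@]2(C)CCOCc2ccc(OC)cc2
F5 | step 14 | 3-(hydroxymethyl)butenolide (hydroxyl in place of bromide in 23) | O=C1O[C@@H](C=C1CO)/C=C(/CO[Si](C)(C)C(C)(C)C)[C@@H](O[Si](C)(C)C(C)(C)C)C[C@H]2O[C@]2(C)CCOCc2ccc(OC)cc2
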